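The cyclohexane ring (benzofuranone numbering) is opened at the two bonds that flank the C6 oxygen function one position away: C4–C5, to the gem-dimethyl quaternary carbon, and C7–C7a, to the methyl-bearing lactone carbinol. C5–C6–C7 is then one acetone unit, supplied by 2-methoxypropene to an acyclic Morita–Baylis–Hillman-type alcohol. In one flask a Saucy–Marbet Claisen rearrangement forges C4–C5 and sets a Z 1,5-diketo enoate, and (R)-proline closes C7–C7a by enamine aldolisation; the new tertiary alkoxide lactonises onto the cis ester. The step exploits that C4 and C7a are both β to C6 and that the butenolide carbons C2–C3 hang from C3a. Reduction and palmitoylation follow.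

Key step: step 2

Step 1
Reactants: 1 pent-3-yn-2-one; 2 ethyl glyoxylate
Product: 4 ethyl 3-acetyl-2-hydroxy-4-methylpent-3-enoate (racemic), via allenolate 3 (not isolated)
Conditions: MeLi (2.1 equiv), CuI (1.05 equiv), Et2O, −30 °C (Me2CuLi); 1, THF, −78 °C; then 2, −78 to −40 °C; aq. NH4Cl
Reagents that add atoms: methyllithium, C[Li]
Why: Conjugate addition of the Gilman reagent Me2CuLi to the ynone gives the β,β-dimethyl allenolate 3, which is trapped at its central carbon by the aldehyde of 2 (tandem cuprate addition/aldol, the organometallic entry to Morita–Baylis–Hillman-type adducts); the carbinol centre forms as a racemate, which does not matter because this carbon becomes sp2 in step 2.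

Step 2
Reactants: 4 ethyl 3-acetyl-2-hydroxy-4-methylpent-3-enoate; 5 2-methoxypropene
Product: 9 (7aR)-4,4,7a-trimethyl-5,7a-dihydro-1-benzofuran-2,6(4H,7H)-dione [(R)-dehydrololiolide], via isopropenyl ether 6 (not isolated), via diketo ester 7 (not isolated), via ketol 8 (not isolated)
Conditions: 5 (8 equiv), pyridinium p-toluenesulfonate (2 mol %), toluene, sealed tube, 130 °C; volatiles removed; (R)-proline (30 mol %), DMSO, 25 °C
Reagents that add atoms: none
Why: Acid-catalysed exchange of the carbinol of 4 with 5 gives the allyl isopropenyl ether 6, which undergoes a [3,3]-sigmatropic Saucy–Marbet Claisen rearrangement through a chair transition state: the enol ether CH2 bonds to the isopropylidene carbon (C4–C5, a quaternary centre), the double bond moves to C3a=C3 and the methyl ketone is released, the closest precedents being Claisen rearrangements of Morita–Baylis–Hillman adducts. The ester should sit pseudo-equatorial, since the axial position is syn to the axial methyl of the CMe2 terminus and to the enol ether methyl, so that 7 forms with the ester cis to the acetyl group (Z). (R)-Proline then condenses with the unhindered methyl ketone of 7 and the enamine adds to the acetyl carbonyl in a 6-(enolendo)-exo-trig aldolisation of the Hajos–Parrish type (C7–C7a), after which the tertiary hydroxyl of 8 acylates on the cis ester (5-exo-trig lactonisation) with loss of ethanol. C7a is set by the catalyst through the carboxylic acid-directed Houk–List transition state; by analogy with the Hajos–Parrish ketol, in which (S)-proline gives the S carbinol with the same substituent ranking, (R)-proline should give 7aR. The step needs carbonyl addition to win over conjugate attack at C3 and over aldolisation in the reverse sense: the acetyl group is twisted out of conjugation by 1,3-allylic strain with the cis ester, so that C3 is only the α-carbon of an enoate, enamine formation is confined to the less hindered ketone, and of all reversible aldol adducts only 8 can lactonise.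

Step 3
Reactants: 9 (R)-dehydrololiolide
Product: 10 (6S,7aR)-6-hydroxy-4,4,7a-trimethyl-5,6,7,7a-tetrahydro-1-benzofuran-2(4H)-one [(−)-loliolide]
Conditions: LiBH(s-Bu)3 (1.1 equiv), THF, −78 °C; aq. NH4Cl
Reagents that add atoms: none
Why: Reduction with a bulky trialkylborohydride: the hydride should enter the C6 carbonyl from the face opposite the two syn-axial methyl groups on C4 and C7a (equatorial attack, as on 3,3,5-trimethylcyclohexanone), which gives the axial 6S alcohol cis to the C7a methyl, and −78 °C should keep the butenolide and the β-acyloxy ketone intact.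

Step 4
Reactants: 10 (−)-loliolide; 11 hexadecanoyl chloride (palmitoyl chloride)
Product: 12 (6S,7aR)-4,4,7a-trimethyl-2-oxo-2,4,5,6,7,7a-hexahydro-1-benzofuran-6-yl hexadecanoate [(−)-3-O-palmitoylloliolide]
Conditions: 11 (1.5 equiv), pyridine (3 equiv), DMAP (0.2 equiv), CH2Cl2, 0 to 25 °C
Reagents that add atoms: none
Why: DMAP-catalysed O-acylation of the secondary alcohol by the acid chloride (nucleophilic acyl substitution); no stereocentre is touched, so the 6S,7aR configuration is carried into the ester.

Compound list
1 | pent-3-yn-2-one | CC#CC(C)=O | starting material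
2 | ethyl glyoxylate (ethyl 2-oxoacetate) | CCOC(=O)C=O | starting material
3 | lithium 4-methylpenta-2,3-dien-2-olate (allenolate from the cuprate addition) | [Li+].CC([O-])=C=C(C)C | intermediate
4 | ethyl 3-acetyl-2-hydroxy-4-methylpent-3-enoate (racemic) | CCOC(=O)C(O)C(C(C)=O)=C(C)C | intermediate
5 | 2-methoxypropene | COC(C)=C | starting material
6 | ethyl 3-acetyl-4-methyl-2-(prop-1-en-2-yloxy)pent-3-enoate (racemic) | CCOC(=O)C(OC(C)=C)C(C(C)=O)=C(C)C | intermediate
7 | ethyl (2Z)-3-acetyl-4,4-dimethyl-6-oxohept-2-enoate | CCOC(=O)/C=C(\C(C)=O)C(C)(C)CC(C)=O | intermediate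
8 | ethyl (2Z)-[(2R)-2-hydroxy-2,6,6-trimethyl-4-oxocyclohexylidene]acetate | CCOC(=O)/C=C1/C(C)(C)CC(=O)C[C@@]1(C)O | intermediate
9 | (7aR)-4,4,7a-trimethyl-5,7a-dihydro-1-benzofuran-2,6(4H,7H)-dione, (R)-dehydrololiolide | O=C1CC(C)(C)C2=CC(=O)O[C@]2(C)C1 | intermediate
10 | (6S,7aR)-6-hydroxy-4,4,7a-trimethyl-5,6,7,7a-tetrahydro-1-benzofuran-2(4H)-one, (−)-loliolide | O[C@H]1CC(C)(C)C2=CC(=O)O[C@]2(C)C1 | intermediate
11 | hexadecanoyl chloride | CCCCCCCCCCCCCCCC(Cl)=O | starting material
12 | (6S,7aR)-4,4,7a-trimethyl-2-oxo-2,4,5,6,7,7a-hexahydro-1-benzofuran-6-yl hexadecanoate | CCCCCCCCCCCCCCCC(=O)O[C@H]1CC(C)(C)C2=CC(=O)O[C@]2(C)C1 | target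

Total step count: 4. Longest linear sequence: 4 steps (1 to 12).

Steps most likely to fail

Step 2. Several processes could derail it:
- conjugate (6-endo) attack of the enamine at C3 in place of carbonyl addition;
- formation of the E ester in the rearrangement, which cannot lactonise;
- weak discrimination of the two faces of the acetyl group by the catalyst;
- erosion of the C7a configuration by retro-aldol or by β-elimination and re-addition of the lactone carboxylate under amine catalysis.

The fallback sets out from 7, obtained by stopping step 2 after the rearrangement, and returns at 10. Heating 7 in aqueous HCl/acetic acid should hydrolyse the ester, equilibrate the enoate geometry and let the keto acid close to the pseudoacid 5-hydroxy-5-methyl-4-(2-methyl-4-oxopentan-2-yl)furan-2(5H)-one F1, in which no enone is left. The acid should then drive the methyl ketone enol onto the acyloxocarbenium carbon (the known ketone condensation of γ-hydroxybutenolides) to give racemic 4,4,7a-trimethyl-5,7a-dihydro-1-benzofuran-2,6(4H,7H)-dione F2. LiBH(s-Bu)3 reduces F2 to racemic loliolide F3, which is esterified with (S)-2-methoxy-2-phenylacetic acid (DCC, DMAP). The (6S,7aR)-loliolide (S)-2-methoxy-2-phenylacetate F4 is separated from its diastereomer by chromatography and cleaved with K2CO3 in methanol to 10.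

Step 1. The methyl nucleophile may add 1,2 to the ynone, the allenolate may be protonated or oligomerise before it meets the aldehyde, and residual methylcopper may attack 2. The fallback sets out from 2 and returns at 4, with commercial mesityl oxide (4-methylpent-3-en-2-one) in place of 1. Mesityl oxide is brominated with Br2 to 3,4-dibromo-4-methylpentan-2-one F5 and dehydrobrominated with Et3N to 3-bromo-4-methylpent-3-en-2-one F6. F6 is coupled with 2 by the Nozaki–Hiyama–Kishi reaction (CrCl2, catalytic NiCl2, DMF), in which the alkenylchromium species adds to the aldehyde and leaves the ketone alone, to give 4.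

Step 3. The basic borohydride may reduce the butenolide in conjugate fashion or trigger β-elimination of the lactone carboxylate from the β-acyloxy ketone. The fallback sets out from 9 and returns at 10. Ionic hydrogenation under acid (Et3SiH in CF3CO2H, 0 °C) should deliver hydride to the protonated C6 carbonyl from the same unhindered face and give (6S,7aR)-4,4,7a-trimethyl-2-oxo-2,4,5,6,7,7a-hexahydro-1-benzofuran-6-yl trifluoroacetate F7. NaHCO3 in methanol then removes the trifluoroacetyl group to give 10.

Further compounds
F1 | step 2 | 5-hydroxy-5-methyl-4-(2-methyl-4-oxopentan-2-yl)furan-2(5H)-one (racemic pseudoacid) | CC(=O)CC(C)(C)C1=CC(=O)OC1(C)O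
F2 | step 2 | racemic 4,4,7a-trimethyl-5,7a-dihydro-1-benzofuran-2,6(4H,7H)-dione | O=C1CC(C)(C)C2=CC(=O)OC2(C)C1
F3 | step 2 | racemic loliolide, (6S,7aR) and (6R,7aS) pair | O[C@H]1CC(C)(C)C2=CC(=O)O[C@]2(C)C1.O[C@@H]1CC(C)(C)C2=CC(=O)O[C@@]2(C)C1
F4 | step 2 | (6S,7aR)-loliolide (S)-2-methoxy-2-phenylacetate | CO[C@H](C(=O)O[C@H]1CC(C)(C)C2=CC(=O)O[C@]2(C)C1)c1ccccc1
F5 | step 1 | 3,4-dibromo-4-methylpentan-2-one (racemic) | CC(=O)C(Br)C(C)(C)Br
F6 | step 1 | 3-bromo-4-methylpent-3-en-2-one | CC(=O)C(Br)=C(C)C
F7 | step 3 | (6S,7aR)-4,4,7a-trimethyl-2-oxo-2,4,5,6,7,7a-hexahydro-1-benzofuran-6-yl trifluoroacetate | O=C(O[C@H]1CC(C)(C)C2=CC(=O)O[C@]2(C)C1)C(F)(F)F
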